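Follow E.

| flask | Q | X | Z | remark | time |
|---|---|---|---|---|---|
| dusk | 0.11 M | 0.44 M | 0.055 M | run made earlier |  |
| dawn | 0.11 M | 0.22 M | 0.055 M | run made earlier |  |
| summer | 0.11 M | 0.33 M | 0.055 M | run made earlier |  |
| amber | 0.11 M (fed, over 2.40 d) | 0.440 M | 0.0550 M | a stirred flask in which Q is dosed at a steady rate over 2.40 d without added volume, worked up at 3.0 d | 3.0 d |
| ochre | 0.11 M | 0.440 M | 0.0550 M | a closed flask charged with all of it at once and left for 3.0 d | 3.0 d |
| grey | 0.11 M | 0.440 M (fed, over 2.40 d) | 0.0550 M | all but X at the start; X goes in evenly over 2.40 d, the run ends at 3.0 d | 3.0 d |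
| blue | 0.11 M | 0.440 M | 0.0550 M | one stirred flow tank at steady state, fed with the mixture as stated, mean residence time 3.0 d |  |

- dusk (time / h: E / %, J / %): 4.00: 19.1, 1.0; 10.0: 34.6, 5.5; 20.0: 41.8, 15.2; 30.0: 39.6, 25.4; 40.0: 35.1, 34.1
- dawn (time / d: E / %, J / %): 0.333: 32.4, 2.0; 0.833: 48.8, 8.4; 1.67: 48.8, 20.6; 2.50: 41.5, 30.1; 4.00: 28.9, 43.8
- summer (time / d: E / %, J / %): 0.333: 31.9, 2.5; 0.833: 45.1, 12.4; 1.67: 40.6, 28.1; 2.50: 31.5, 40.0; 4.00: 17.8, 54.5

(readings scatter by 0.3 percentage points)

- order of the set-ups by the amount of E at the outlet or at the end, in percent of the Q put in, highest first (amber / ochre / grey / blue)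
- amount of E at the outlet or at the end, in percent of the Q put in, amber
- amount of E at the outlet or at the end, in percent of the Q put in, ochre
- amount of E at the outlet or at the end, in percent of the Q put in, grey
- amount of E at the outlet or at the end, in percent of the Q put in, blue

- the stated concentrations are those of everything mixed, before any reaction; amounts are the same in each set-up
- the analysis behind the earlier runs scatters by 0.3 percentage points, standard deviation
- the feed brings no volume worth counting
- the earlier runs were made in a closed, stirred flask

Run dusk in slow motion. In the first instants E climbs while J lags, 19.1% against 1.0% at 4.00 h. In the middle E tops out among the readings at 41.8% at 20.0 h, and J gathers pace. Late on, E falls as J rises.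

Now ask for the end state. In dawn E plus J reads 72.7% at 4.00 d, so a quarter of the Q shows as neither. Take that reading as the ceiling, with E draining towards J. Dawn reaches half of it by 0.333 d; count that as the delay between Q arriving and E appearing.

Then ask how fast E drains. Between 20.0 h and 30.0 h in dusk, multiply the mean E by the interval and divide by the gain in J. This gives 1.66 d, the lifetime of E: the mean time an E lasts before it becomes J, at 0.44 M of X. The same reckoning in dawn, from 0.833 d to 1.67 d, gives 3.35 d, twice as long at half the X. So treat the loss as pseudo-first-order, with the lifetime inverse to X.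

My reckoning: in ochre, E made after the delay has 2.67 d to survive, so the ceiling times the surviving share gives 14.6%. In amber, the middle of the dose arrives at 1.20 d, which leaves 1.47 d and, on the same ceiling, an estimate of 30.1%, twice the estimate for ochre.

The forecast differs: grey > ochre > blue > amber, with ochre 18.5%, grey 28.2%, blue 18.4% and amber 11.8%, the last on the ground that “late-fed Q meets dead catalyst”.

The flask gives amber > grey > blue > ochre: amber 32.3%, ochre 18.5%, grey 27.6%, blue 24.1%.

    X + E → J (k = 0.0585 M⁻¹ h⁻¹)
    Q → E (k = 0.0607 h⁻¹)
    Q + Z → G (k = 0.615 M⁻¹ h⁻¹)

Compare the time left with the lifetime. In amber, half of the turnover of Q into E up to the end is done by 1.64 d, leaving 1.36 d, shorter than the lifetime; in ochre, taking instead the half-life of Q by that step alone, 0.48 d, leaves 2.52 d, longer than the lifetime.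

Now take a neighbour of amber, dosed alike but charged with 0.26 M of X. Reckoned inverse to X, the lifetime becomes 2.81 d, so over the same 1.36 d expect a share of 0.617 of amber's final E plus J to stand as E, an estimate of 41.2%. The neighbour gives 42.7% of E.

The readings come from a simulation for substances that don't exist, and the scatter is random.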